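**Retrosynthetic overview**

- Feature: in unit 1 (the 4'-methoxyflavone half: benzo ring A, pyranone ring C, anisyl ring B), ring A (C4a, C5, C6, C7, C8, C8a) is a phloroglucinol ring that carries unit 2 (the 8''-linked genkwanin half) on C6. Once C4–C4a is cut, the two carbons flanking the oxygen para to the biaryl bond (future C4a and C8) are equivalent, so an acylative closure from that oxygen can only give the 6-linkage.
- Disconnection 1 (last): ring C at C4–C4a, Friedel–Crafts closure of a (Z)-β-aryloxycinnamic acid in Eaton's reagent.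
- Disconnection 2: O1–C2, addition of the single free phenol of an 8''-arylated genkwanin to tert-butyl 3-(4-methoxyphenyl)propiolate. The oxygen para to the biaryl bond is marked beforehand by a silyl ether; the flanking oxygens, 5''-O and 4'''-O carry benzyl ethers.
- Disconnection 3: biaryl bond C6–C8'', Negishi coupling of 8''-iodo-4',5-di-O-benzylgenkwanin with a 2,6-bis(benzyloxy)-4-silyloxyphenylzinc reagent.
- Ring order: the three rings of unit 2 come intact from genkwanin, ring A from 3,5-bis(benzyloxy)phenol, ring B from the arylpropiolic acid. Ring C is the only ring made, in the last step.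

Key step: step 10

Assumption: the C6–C8'' axis bears four ortho oxygen substituents and may be configurationally stable; the given structure carries no axial descriptor, so the racemate is taken as the target.

**Route**

Step 1
Reactants: 1 genkwanin
Product: 2 5-(benzyloxy)-2-[4-(benzyloxy)phenyl]-7-methoxy-4H-chromen-4-one (4',5-di-O-benzylgenkwanin)
Conditions: BnBr, K2CO3, DMF, 80 °C
Reagents that add atoms: benzyl bromide, BrCc1ccccc1
Why: Williamson etherification, easy at the 4'-OH and forced at the hydrogen-bonded 5-OH, which also removes the free ortho-directing phenol that would steer halogenation to C6''.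

Step 2
Reactants: 2 5-(benzyloxy)-2-[4-(benzyloxy)phenyl]-7-methoxy-4H-chromen-4-one
Product: 3 5-(benzyloxy)-2-[4-(benzyloxy)phenyl]-8-iodo-7-methoxy-4H-chromen-4-one
Conditions: I2, AgO2CCF3, CH2Cl2, 0 °C → rt
Reagents that add atoms: iodine, II
Why: Electrophilic aromatic iodination of a 5,7-dialkoxyflavone, which under iodine/silver salt conditions should go to C8'' (para to the 5''-ether, ortho to 7''-OMe and O1'') rather than to C6'' crowded between two alkoxy groups; the site is to be confirmed by NOE from the remaining H6'' to both flanking O-alkyl groups.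

Step 3
Reactants: 4 3,5-bis(benzyloxy)phenol
Product: 5 [3,5-bis(benzyloxy)phenoxy]tri(propan-2-yl)silane
Conditions: i-Pr3SiCl, imidazole, DMF, rt
Reagents that add atoms: triisopropylsilyl chloride, CC(C)[Si](Cl)(C(C)C)C(C)C
Why: Standard phenol silylation; the bulky silyl ether marks the oxygen that will become O1 and leaves the carbon between the two benzyloxy groups as the only doubly activated site for metalation.

Step 4
Reactants: 5 [3,5-bis(benzyloxy)phenoxy]tri(propan-2-yl)silane; 3 5-(benzyloxy)-2-[4-(benzyloxy)phenyl]-8-iodo-7-methoxy-4H-chromen-4-one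
Product: 8 5-(benzyloxy)-2-[4-(benzyloxy)phenyl]-8-{2,6-bis(benzyloxy)-4-[tri(propan-2-yl)silyloxy]phenyl}-7-methoxy-4H-chromen-4-one, via aryllithium 6 (not isolated), via arylzinc chloride 7 (not isolated)
Conditions: 5, n-BuLi, Et2O, 0 °C → rt; ZnCl2, THF; then 3, Pd2(dba)3 (cat.), RuPhos (cat.), THF/NMP, 70 °C
Reagents that add atoms: none
Why: Directed ortho-lithiation at the carbon flanked by two alkoxy groups, transmetalation to zinc and Negishi coupling with a bulky dialkylbiarylphosphine, a combination known to give tetra-ortho-substituted biaryls and to leave a chromone carbonyl untouched.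

Step 5
Reactants: 8 5-(benzyloxy)-2-[4-(benzyloxy)phenyl]-8-{2,6-bis(benzyloxy)-4-[tri(propan-2-yl)silyloxy]phenyl}-7-methoxy-4H-chromen-4-one
Product: 9 5-(benzyloxy)-2-[4-(benzyloxy)phenyl]-8-[2,6-bis(benzyloxy)-4-hydroxyphenyl]-7-methoxy-4H-chromen-4-one
Conditions: Bu4NF, AcOH, THF, 0 °C → rt
Reagents that add atoms: none
Why: Buffered fluoride cleavage of an aryl silyl ether frees only the oxygen para to the biaryl bond, while the four benzyl ethers stay.

Step 6
Reactants: 10 3-(4-methoxyphenyl)propiolic acid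
Product: 11 tert-butyl 3-(4-methoxyphenyl)prop-2-ynoate
Conditions: tert-butyl 2,2,2-trichloroacetimidate, CH2Cl2/cyclohexane, rt
Reagents that add atoms: tert-butyl 2,2,2-trichloroacetimidate, CC(C)(C)OC(=N)C(Cl)(Cl)Cl
Why: Imidate tert-butylation of a carboxylic acid at room temperature, avoiding the heat and nucleophilic catalysts that an arylpropiolic acid tolerates poorly.

Step 7
Reactants: 9 5-(benzyloxy)-2-[4-(benzyloxy)phenyl]-8-[2,6-bis(benzyloxy)-4-hydroxyphenyl]-7-methoxy-4H-chromen-4-one; 11 tert-butyl 3-(4-methoxyphenyl)prop-2-ynoate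
Product: 12 tert-butyl (Z)-3-(3,5-bis(benzyloxy)-4-{5-(benzyloxy)-2-[4-(benzyloxy)phenyl]-7-methoxy-4-oxo-4H-chromen-8-yl}phenoxy)-3-(4-methoxyphenyl)prop-2-enoate
Conditions: Cs2CO3, DMF, 70 °C
Reagents that add atoms: none
Why: Base-mediated oxa-Michael addition of the only free phenoxide to the alkynoate, anti addition placing the ester cis to the aryloxy group (Z); a minor (E) isomer is harmless because the geometry equilibrates under the acid of step 10.

Step 8
Reactants: 12 tert-butyl (Z)-3-(3,5-bis(benzyloxy)-4-{5-(benzyloxy)-2-[4-(benzyloxy)phenyl]-7-methoxy-4-oxo-4H-chromen-8-yl}phenoxy)-3-(4-methoxyphenyl)prop-2-enoate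
Product: 13 (Z)-3-(3,5-bis(benzyloxy)-4-{5-(benzyloxy)-2-[4-(benzyloxy)phenyl]-7-methoxy-4-oxo-4H-chromen-8-yl}phenoxy)-3-(4-methoxyphenyl)prop-2-enoic acid
Conditions: CF3CO2H, CH2Cl2, 0 °C → rt
Reagents that add atoms: none
Why: Anhydrous acidolysis of the tert-butyl ester with loss of 2-methylpropene, which the benzyl ethers and the ester-deactivated enol ether should survive.

Step 9
Reactants: 13 (Z)-3-(3,5-bis(benzyloxy)-4-{5-(benzyloxy)-2-[4-(benzyloxy)phenyl]-7-methoxy-4-oxo-4H-chromen-8-yl}phenoxy)-3-(4-methoxyphenyl)prop-2-enoic acid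
Product: 14 (Z)-3-{3,5-dihydroxy-4-[5-hydroxy-2-(4-hydroxyphenyl)-7-methoxy-4-oxo-4H-chromen-8-yl]phenoxy}-3-(4-methoxyphenyl)prop-2-enoic acid
Conditions: BCl3, C6HMe5, CH2Cl2, −78 °C; aqueous work-up
Reagents that add atoms: none
Why: Low-temperature Lewis-acid debenzylation of aryl benzyl ethers with pentamethylbenzene as a non-basic benzyl cation trap, conditions that spare aryl methyl ethers and alkenes and keep benzyl cations off the electron-rich ring A.

Step 10
Reactants: 14 (Z)-3-{3,5-dihydroxy-4-[5-hydroxy-2-(4-hydroxyphenyl)-7-methoxy-4-oxo-4H-chromen-8-yl]phenoxy}-3-(4-methoxyphenyl)prop-2-enoic acid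
Product: 15 5,7-dihydroxy-6-[5-hydroxy-2-(4-hydroxyphenyl)-7-methoxy-4-oxo-4H-chromen-8-yl]-2-(4-methoxyphenyl)-4H-chromen-4-one (CNP0290866.0, racemic about the C6–C8'' axis)
Conditions: Eaton's reagent (P2O5 in MeSO3H), rt → 40 °C; ice water
Reagents that add atoms: none
Why: Eaton's reagent turns the carboxylic acid into a mixed anhydride or acylium ion, and reversible protonation at C3 of the enol ether lets any (E) isomer pass into the (Z) form in which the acyl carbon lies next to ring A. The acyl carbon then attacks the ring carbon ortho to the ether oxygen (also ortho and para to the two free hydroxyls) and rearomatisation gives the C4–C4a bond; the closest known reaction is the Ruhemann flavone synthesis, the acid-mediated intramolecular Friedel–Crafts acylation of β-aryloxycinnamic acids. Ring C closes as a six-membered ring in a 6-exo-trig sense at the activated carbonyl, with O1, C2 and C3 already in place. No stereocentre is formed; the two ortho carbons are enantiotopic, so the C6–C8'' axis becomes stereogenic only here and forms as the racemate, nothing in the substrate controlling it. The step needs closure onto ring A and the 6- rather than the 8-linkage: the ring oxygen sits on the oxygen para to the biaryl carbon, so both attack sites give the same 6-linked constitution, while attack on the anisyl ring would need a five-membered indenone closure meta to its methoxy group and should not compete. A moderate temperature is chosen so that neither C-sulfonylation of ring A nor acid-induced opening and reclosure of the 5,7-dihydroxyflavone (Wessely–Moser) interferes.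

**Compound list**

1 | genkwanin (5-hydroxy-2-(4-hydroxyphenyl)-7-methoxy-4H-chromen-4-one) | COc1cc(O)c2c(=O)cc(-c3ccc(O)cc3)oc2c1 | starting material
2 | 5-(benzyloxy)-2-[4-(benzyloxy)phenyl]-7-methoxy-4H-chromen-4-one | COc1cc(OCc2ccccc2)c2c(=O)cc(-c3ccc(OCc4ccccc4)cc3)oc2c1 | intermediate
3 | 5-(benzyloxy)-2-[4-(benzyloxy)phenyl]-8-iodo-7-methoxy-4H-chromen-4-one | COc1cc(OCc2ccccc2)c2c(=O)cc(-c3ccc(OCc4ccccc4)cc3)oc2c1I | intermediate
4 | 3,5-bis(benzyloxy)phenol | Oc1cc(OCc2ccccc2)cc(OCc2ccccc2)c1 | starting material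
5 | [3,5-bis(benzyloxy)phenoxy]tri(propan-2-yl)silane | CC(C)[Si](Oc1cc(OCc2ccccc2)cc(OCc2ccccc2)c1)(C(C)C)C(C)C | intermediate
6 | {2,6-bis(benzyloxy)-4-[tri(propan-2-yl)silyloxy]phenyl}lithium | [Li]c1c(OCc2ccccc2)cc(O[Si](C(C)C)(C(C)C)C(C)C)cc1OCc1ccccc1 | intermediate
7 | {2,6-bis(benzyloxy)-4-[tri(propan-2-yl)silyloxy]phenyl}zinc chloride | Cl[Zn]c1c(OCc2ccccc2)cc(O[Si](C(C)C)(C(C)C)C(C)C)cc1OCc1ccccc1 | intermediate
8 | 5-(benzyloxy)-2-[4-(benzyloxy)phenyl]-8-{2,6-bis(benzyloxy)-4-[tri(propan-2-yl)silyloxy]phenyl}-7-methoxy-4H-chromen-4-one | COc1cc(OCc2ccccc2)c2c(=O)cc(-c3ccc(OCc4ccccc4)cc3)oc2c1-c1c(OCc2ccccc2)cc(O[Si](C(C)C)(C(C)C)C(C)C)cc1OCc1ccccc1 | intermediate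
9 | 5-(benzyloxy)-2-[4-(benzyloxy)phenyl]-8-[2,6-bis(benzyloxy)-4-hydroxyphenyl]-7-methoxy-4H-chromen-4-one | COc1cc(OCc2ccccc2)c2c(=O)cc(-c3ccc(OCc4ccccc4)cc3)oc2c1-c1c(OCc2ccccc2)cc(O)cc1OCc1ccccc1 | intermediate
10 | 3-(4-methoxyphenyl)propiolic acid | COc1ccc(C#CC(=O)O)cc1 | starting material
11 | tert-butyl 3-(4-methoxyphenyl)prop-2-ynoate | COc1ccc(C#CC(=O)OC(C)(C)C)cc1 | intermediate
12 | tert-butyl (Z)-3-(3,5-bis(benzyloxy)-4-{5-(benzyloxy)-2-[4-(benzyloxy)phenyl]-7-methoxy-4-oxo-4H-chromen-8-yl}phenoxy)-3-(4-methoxyphenyl)prop-2-enoate | CC(C)(C)OC(=O)/C=C(\Oc1cc(OCc2ccccc2)c(-c2c(OC)cc(OCc3ccccc3)c3c(=O)cc(-c4ccc(OCc5ccccc5)cc4)oc23)c(OCc2ccccc2)c1)c1ccc(OC)cc1 | intermediate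
13 | (Z)-3-(3,5-bis(benzyloxy)-4-{5-(benzyloxy)-2-[4-(benzyloxy)phenyl]-7-methoxy-4-oxo-4H-chromen-8-yl}phenoxy)-3-(4-methoxyphenyl)prop-2-enoic acid | OC(=O)/C=C(\Oc1cc(OCc2ccccc2)c(-c2c(OC)cc(OCc3ccccc3)c3c(=O)cc(-c4ccc(OCc5ccccc5)cc4)oc23)c(OCc2ccccc2)c1)c1ccc(OC)cc1 | intermediate
14 | (Z)-3-{3,5-dihydroxy-4-[5-hydroxy-2-(4-hydroxyphenyl)-7-methoxy-4-oxo-4H-chromen-8-yl]phenoxy}-3-(4-methoxyphenyl)prop-2-enoic acid | OC(=O)/C=C(\Oc1cc(O)c(-c2c(OC)cc(O)c3c(=O)cc(-c4ccc(O)cc4)oc23)c(O)c1)c1ccc(OC)cc1 | intermediate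
15 | 5,7-dihydroxy-6-[5-hydroxy-2-(4-hydroxyphenyl)-7-methoxy-4-oxo-4H-chromen-8-yl]-2-(4-methoxyphenyl)-4H-chromen-4-one (CNP0290866.0) | COc1ccc(-c2cc(=O)c3c(O)c(-c4c(OC)cc(O)c5c(=O)cc(-c6ccc(O)cc6)oc45)c(O)cc3o2)cc1 | target

**Step count and risks**

Total step count: 10. Longest linear sequence: 8 steps (1, 2, 4, 5, 7, 8, 9, 10 from genkwanin).

Steps most likely to fail:

1. Step 10. The strong acid may protonate C3 and expel the arylphloroglucinol (retro-addition), which can recombine to a 4-arylcoumarin; ring A may be C-sulfonylated; or the product may isomerise by ring opening and reclosure. The fallback sets out from phenol 9 and returns at 15, closing ring C by palladium carbonylation instead of acid. Iodination of 9 with N-iodosuccinimide (CH2Cl2, 0 °C) at one of the two equivalent carbons ortho to the free hydroxyl should give 5-(benzyloxy)-2-[4-(benzyloxy)phenyl]-8-[2,6-bis(benzyloxy)-4-hydroxy-3-iodophenyl]-7-methoxy-4H-chromen-4-one F1. Carbonylative Sonogashira annulation of F1 with 1-ethynyl-4-methoxybenzene under CO (1 atm) with PdCl2(PPh3)2 in Et2NH at 60 °C should pass through the ortho-hydroxyaryl ynone and give 5,7-bis(benzyloxy)-6-{5-(benzyloxy)-2-[4-(benzyloxy)phenyl]-7-methoxy-4-oxo-4H-chromen-8-yl}-2-(4-methoxyphenyl)-4H-chromen-4-one F2. BCl3/C6HMe5 (CH2Cl2, −78 °C) then frees the four phenols to give 15. The 6-linkage stays fixed because only the oxygen para to the biaryl bond is free.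

2. Step 4. Transmetalation and reductive elimination at the four-fold ortho-substituted axis may be slow, so that reduction of iodide 3 and homocoupling take over; during lithiation, deprotonation at a benzylic OCH2 with a 1,2-Wittig shift may also compete. The fallback sets out from iodide 3 and aryllithium 6 and returns at 8, with the polarity of the coupling reversed. Miyaura borylation of 3 (B2pin2, PdCl2(dppf), KOAc, dioxane, 90 °C) should give 5-(benzyloxy)-2-[4-(benzyloxy)phenyl]-7-methoxy-8-(4,4,5,5-tetramethyl-1,3,2-dioxaborolan-2-yl)-4H-chromen-4-one F3. Quenching 6 with I2 at −78 °C should give [3,5-bis(benzyloxy)-4-iodophenoxy]tri(propan-2-yl)silane F4. Suzuki–Miyaura coupling of F3 with F4 (Pd(OAc)2, SPhos, K3PO4, toluene/H2O, 100 °C) should then deliver 8.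

3. Step 7. Conjugate addition to the donor-substituted alkynoate may be sluggish, and the ambident phenoxide may attack through carbon, which after lactonisation would lead towards a 4-arylcoumarin. The fallback sets out from alkynoate 11 (with phenol 9) and returns at 12, replacing addition to the alkyne by substitution at an sp2 carbon. Anti hydrochlorination of 11 (LiCl, AcOH, MeCN, 80 °C) should give tert-butyl (Z)-3-chloro-3-(4-methoxyphenyl)prop-2-enoate F5. Addition–elimination of the phenoxide of 9 on F5 (K2CO3, DMF, 40 °C), through an ester enolate and with retention of geometry, should then give 12.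

**Further compounds**

F1 | step 10 | 5-(benzyloxy)-2-[4-(benzyloxy)phenyl]-8-[2,6-bis(benzyloxy)-4-hydroxy-3-iodophenyl]-7-methoxy-4H-chromen-4-one | COc1cc(OCc2ccccc2)c2c(=O)cc(-c3ccc(OCc4ccccc4)cc3)oc2c1-c1c(OCc2ccccc2)cc(O)c(I)c1OCc1ccccc1
F2 | step 10 | 5,7-bis(benzyloxy)-6-{5-(benzyloxy)-2-[4-(benzyloxy)phenyl]-7-methoxy-4-oxo-4H-chromen-8-yl}-2-(4-methoxyphenyl)-4H-chromen-4-one | COc1ccc(-c2cc(=O)c3c(OCc4ccccc4)c(-c4c(OC)cc(OCc5ccccc5)c5c(=O)cc(-c6ccc(OCc7ccccc7)cc6)oc45)c(OCc4ccccc4)cc3o2)cc1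
F3 | step 4 | 5-(benzyloxy)-2-[4-(benzyloxy)phenyl]-7-methoxy-8-(4,4,5,5-tetramethyl-1,3,2-dioxaborolan-2-yl)-4H-chromen-4-one | COc1cc(OCc2ccccc2)c2c(=O)cc(-c3ccc(OCc4ccccc4)cc3)oc2c1B1OC(C)(C)C(C)(C)O1
F4 | step 4 | [3,5-bis(benzyloxy)-4-iodophenoxy]tri(propan-2-yl)silane | CC(C)[Si](Oc1cc(OCc2ccccc2)c(I)c(OCc2ccccc2)c1)(C(C)C)C(C)C
F5 | step 7 | tert-butyl (Z)-3-chloro-3-(4-methoxyphenyl)prop-2-enoate | CC(C)(C)OC(=O)/C=C(\Cl)c1ccc(OC)cc1
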